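Late in a run, the question is how much of the charge is still on its way to product and how much has left for good, and I wanted this for teal, grey and violet at 4.0 d.

| flask | starting material | protic impurity | free catalyst | remark | time |
|---|---|---|---|---|---|
| cedar | 2 M | 0.21 M | 20 mM | run made earlier |  |
| ash | 2 M | 0.26 M | 20 mM | run made earlier |  |
| maple | 2 M | 0.27 M | 20 mM | run made earlier |  |
| teal | 2.0 M | 0.200 M | 20 mM |  | 4.0 d |
| grey | 2.0 M | 0.240 M | 20 mM |  | 4.0 d |
| violet | 2.0 M | 0.290 M | 20 mM |  | 4.0 d |

- which of these there is most of at the end, counted by the starting material in it, teal (catalyst intermediate / starting material / product)
- which of these there is most of at the end, counted by the starting material in it, grey (catalyst intermediate / starting material / product)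
- which of these there is most of at the end, counted by the starting material in it, violet (catalyst intermediate / starting material / product)
- amount of the one of these that there is most of at the end, in percent of the starting material charged, teal
- amount of the one of these that there is most of at the end, in percent of the starting material charged, grey
- amount of the one of these that there is most of at the end, in percent of the starting material charged, violet

| run | time / h | starting material / % | product / % | catalyst intermediate / % |
|---|---|---|---|---|
| cedar | 4.00 | 79 | 6 | 1 |
| cedar | 8.00 | 73 | 17 | 0 |
| cedar | 20.0 | 55 | 39 | 1 |
| cedar | 50.0 | 22 | 69 | 0 |
| ash | 12.0 | 65 | 23 | 2 |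
| ash | 25.0 | 45 | 41 | 2 |
| ash | 40.0 | 29 | 58 | 0 |
| ash | 50.0 | 19 | 68 | 0 |
| maple | 4.00 | 78 | 7 | 0 |
| maple | 8.00 | 72 | 14 | 0 |
| maple | 20.0 | 53 | 34 | 2 |
| maple | 50.0 | 19 | 65 | 0 |

(standard deviation of a reading: 1.5 percentage points)

- the analysis behind the earlier runs scatters by 1.5 percentage points, standard deviation

I read the cedar table first. Between 20.0 h and 50.0 h starting material fell by 33 percentage points and product rose by 30 points, so nearly all of that late consumption became product. By 4.00 h, however, cedar had lost 21 points of starting material and shown only 6% of product, so an early loss had run ahead of the product.

Then I added the three columns in each row and averaged the rows. The missing share came to 9.50% in cedar, 12.0% in ash and 14.0% in maple. The ratios [protic impurity]/[starting material] at the start were 10.5%, 13.0% and 13.5%, and single readings scatter by 1.5 points. I therefore read a one-to-one loss with the protic impurity as its limiting reagent.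

That gave 90.0% for teal, 88.0% for grey and 85.5% for violet: the share of charged starting material in excess of the charged protic impurity, the ceiling.

Below the ceiling stands unreacted starting material. Treating cedar's late fall as first-order gave a time constant, read from two scattered readings, of 32.7 h, and from it I estimated a remainder of 5.40% at 4.0 d. Taking that remainder for all three, I expected product to lead, at 84.6%, 82.6% and 80.1%.

The forecast also chose product, but higher, at 88%, 86% and 83%, holding that “the protic impurity quickly destroys about one equivalent of starting material”.

Teal ended at 86.0% product, grey at 84.2% product and violet at 81.8% product. Teal held 3.96% of starting material at the end, less than my remainder. The teal ceiling minus that amount is 86.0%, and at 40.0 d teal's product stood at 90.0%.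

    starting material + protic impurity → quenched substrate (k = 1.10 /M/h)
    starting material + free catalyst → catalyst intermediate (k = 2.00 /M/h)
    catalyst intermediate → free catalyst + product (k = 4.80 /h)

With 1.2 M of starting material and teal's other charges, a neighbouring flask has a ceiling of 83.3%, lower than teal's. The computed flask gave 80.6% of product, with 2.67% of starting material left.

(The earlier runs and the new flask stem from a simulated flask with made-up constants, and the scatter is random.)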